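**Plan**
- Retrosynthesis: the two catechol O–H groups are first tied into a five-membered 1,3,2-dioxasilole; its C3–O bond is then cut back to C3–H, then the C2 O–Si bond, and last the ester C(=O)–O bond to the C21 chain.
- Forward: ester exchange joins the C21 chain to the salicylate, the C2 oxygen is tethered to a di-tert-butylsilanol, palladium-catalysed oxygenation forms the C3–O bond and closes the dioxasilole (the only ring made), and fluoride removes silicon.
- Enabling feature: on the benzene ring the C2 oxygen has two ortho carbons, C1 and C3. C1 carries the ester carbon, so a directing group hung on the C2 oxygen can only reach the C3–H bond.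
- Stereochemistry: the target has no stereocentre and no double-bond geometry, so nothing has to be set.

Key step: step 3

Remark on the chemistry: the C3 oxygen of 8 is taken to come from an acetate of PhI(OAc)2 (acetoxylation, then ring closure with the silanol OH leaving in acetic acid), so the oxidant is listed as an atom-adding reagent.

Step 1
Reactants: 1 methyl salicylate; 2 1-heneicosanol
Product: 3 heneicosyl salicylate (heneicosyl 2-hydroxybenzoate)
Conditions: 1 (3 equiv), Bu2SnO (5 mol %), xylene, 140 °C, MeOH distilled off; excess 1 removed under vacuum
Reagents that add atoms: none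
Why: Tin-catalysed transesterification is an equilibrium that should be driven to the long-chain ester by removal of methanol and excess 1, the primary alcohol being a far better acyl acceptor than the hydrogen-bonded phenol, as in the technical preparation of higher alkyl salicylates.

Step 2
Reactants: 3 heneicosyl salicylate; 4 di-tert-butylsilyl bis(trifluoromethanesulfonate)
Product: 6 heneicosyl 2-{[di-tert-butyl(hydroxy)silyl]oxy}benzoate, via aryloxysilyl triflate 5 (not isolated)
Conditions: 4 (1.2 equiv), 2,6-lutidine (3 equiv), CH2Cl2, 0 °C, slow addition of 3; then H2O, THF, 0 °C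
Reagents that add atoms: di-tert-butylsilyl bis(trifluoromethanesulfonate) (compound 4), CC(C)(C)[Si](OS(=O)(=O)C(F)(F)F)(OS(=O)(=O)C(F)(F)F)C(C)(C)C; water, O
Why: O-Silylation of a phenol with a silyl bis-triflate followed by hydrolysis (two nucleophilic substitutions at silicon) should work because the highly electrophilic ditriflate overcomes the hydrogen bond and the ortho ester, the tert-butyl groups stop the reaction at the mono-aryloxy triflate 5, and the remaining Si–OTf bond is hydrolysed much faster than the hindered aryl O–Si bond.

Step 3
Reactants: 6 heneicosyl 2-{[di-tert-butyl(hydroxy)silyl]oxy}benzoate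
Product: 8 heneicosyl 2,2-di-tert-butyl-1,3,2-benzodioxasilole-4-carboxylate, via C3 acetate 7 (not isolated)
Conditions: Pd(OPiv)2 (10 mol %), PhI(OAc)2 (2 equiv), toluene, 100 °C; quick filtration through a short silica pad, used promptly
Reagents that add atoms: (diacetoxyiodo)benzene, PhI(OAc)2, CC(=O)OI(OC(C)=O)c1ccccc1
Why: The silanol oxygen of 6 coordinates divalent palladium and places it over C3–H, which is cleaved by pivalate-assisted concerted metalation–deprotonation to a six-membered palladacycle (Pd–O–Si–O–C2–C3). PhI(OAc)2 oxidises this palladacycle to a tetravalent palladium acetate, and C3–O reductive elimination gives the C3 acetate 7 and returns divalent palladium. Under the carboxylic acid present, the acetyl group of 7 moves to the adjacent silanol oxygen and the freed C3 oxygen attacks silicon, expelling acetic acid and closing the five-membered 1,3,2-dioxasilole by a 5-exo substitution at silicon (the only ring formed). The closest known reaction type is the silanol-directed, palladium-catalysed ortho C–H oxygenation of phenols to silicon-bridged catechols with a hypervalent iodine oxidant, a process that accepts electron-poor phenols. No stereocentre is created, so the only selectivity required is the site of oxygenation, and the substrate fixes it: the tether on the C2 oxygen can reach only the two ortho carbons, C1 being fully substituted by the ester and C3 alone bearing hydrogen, while C6 next to the weakly coordinating ester lies outside any favourable palladacycle. The silacycle keeps both catechol oxygens bound to silicon, which should protect the product from further oxidation to an ortho-quinone by excess oxidant.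

Step 4
Reactants: 8 heneicosyl 2,2-di-tert-butyl-1,3,2-benzodioxasilole-4-carboxylate
Product: 9 heneicosyl 2,3-dihydroxybenzoate (target)
Conditions: HF·pyridine, THF, 0 °C to rt, polypropylene vessel
Reagents that add atoms: none
Why: Fluoride-mediated desilylation, driven by the strong Si–F bond, should open the strained five-membered bis-aryloxysilane readily and remove silicon as the difluorosilane, while the mildly acidic medium leaves the alkyl ester intact and keeps the catechol protonated and so safe from air oxidation.

**Compound list**
1 | methyl salicylate | COC(=O)c1ccccc1O | starting material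
2 | 1-heneicosanol | CCCCCCCCCCCCCCCCCCCCCO | starting material
3 | heneicosyl salicylate (heneicosyl 2-hydroxybenzoate) | CCCCCCCCCCCCCCCCCCCCCOC(=O)c1ccccc1O | intermediate
4 | di-tert-butylsilyl bis(trifluoromethanesulfonate) | CC(C)(C)[Si](OS(=O)(=O)C(F)(F)F)(OS(=O)(=O)C(F)(F)F)C(C)(C)C | starting material
5 | heneicosyl 2-{[di-tert-butyl(trifluoromethanesulfonyloxy)silyl]oxy}benzoate (not isolated) | CCCCCCCCCCCCCCCCCCCCCOC(=O)c1ccccc1O[Si](OS(=O)(=O)C(F)(F)F)(C(C)(C)C)C(C)(C)C | intermediate
6 | heneicosyl 2-{[di-tert-butyl(hydroxy)silyl]oxy}benzoate | CCCCCCCCCCCCCCCCCCCCCOC(=O)c1ccccc1O[Si](O)(C(C)(C)C)C(C)(C)C | intermediate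
7 | heneicosyl 3-acetoxy-2-{[di-tert-butyl(hydroxy)silyl]oxy}benzoate (not isolated) | CCCCCCCCCCCCCCCCCCCCCOC(=O)c1cccc(OC(C)=O)c1O[Si](O)(C(C)(C)C)C(C)(C)C | intermediate
8 | heneicosyl 2,2-di-tert-butyl-1,3,2-benzodioxasilole-4-carboxylate | CCCCCCCCCCCCCCCCCCCCCOC(=O)c1cccc2O[Si](C(C)(C)C)(C(C)(C)C)Oc12 | intermediate
9 | heneicosyl 2,3-dihydroxybenzoate | CCCCCCCCCCCCCCCCCCCCCOC(=O)c1cccc(O)c1O | target

Total step count: 4. Longest linear sequence: 4 steps (from 1 or 2 to 9).

**Steps most likely to fail**

Risk 1 (step 3). Three processes could defeat the oxygenation:
- metalation at C3 of an electron-poor ring flanked by the ester may be slower than catalyst decomposition;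
- at 100 °C the silanol OH may add to the neighbouring ester carbonyl and expel the C21 alcohol;
- the strained silacycle may open during filtration.

The fallback sets out from 3 and gives up C–H oxygenation for a carbon-to-oxygen exchange. Magnesium-mediated ortho-formylation (MgCl2, Et3N, paraformaldehyde, MeCN, reflux) can only attack C3 and should give heneicosyl 3-formyl-2-hydroxybenzoate F1. Dakin oxidation (H2O2, Na2CO3, aqueous THF, 0 °C) should then convert the aldehyde into heneicosyl 3-(formyloxy)-2-hydroxybenzoate F2, which is hydrolysed in the same flask. The fallback comes back to the route at 9.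

Risk 2 (step 2). Two processes could spoil the silanol installation:
- the very reactive silyl triflate may engage the ester carbonyl, with loss of the alkyl group;
- hydrolysis may cleave the aryl O–Si bond instead of stopping at the silanol.

The fallback sets out from 3 and builds the silanol through a hydrosilane. The milder di-tert-butylchlorosilane (imidazole, DMF, 60 °C) should give heneicosyl 2-(di-tert-butylsilyloxy)benzoate F3. Bromination of the Si–H bond with N-bromosuccinimide in CH2Cl2 should give heneicosyl 2-[bromo(di-tert-butyl)silyloxy]benzoate F4, which is hydrolysed with aqueous NaHCO3. The fallback comes back to the route at 6.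

Risk 3 (step 1). Three processes could limit the ester exchange:
- the equilibrium may stall;
- the phenol may be acylated at 140 °C to give oligomeric salicylates;
- excess methyl salicylate may be hard to remove from the waxy product.

The fallback sets out from 2 and turns the alcohol into the electrophile. MsCl and Et3N in CH2Cl2 should give heneicosyl methanesulfonate F5. Commercial salicylic acid is then alkylated at the carboxylate only (KHCO3, DMF, 70 °C), the phenol staying protonated under bicarbonate. The fallback comes back to the route at 3.

**Further compounds**
F1 | step 3 | heneicosyl 3-formyl-2-hydroxybenzoate | CCCCCCCCCCCCCCCCCCCCCOC(=O)c1cccc(C=O)c1O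
F2 | step 3 | heneicosyl 3-(formyloxy)-2-hydroxybenzoate | CCCCCCCCCCCCCCCCCCCCCOC(=O)c1cccc(OC=O)c1O
F3 | step 2 | heneicosyl 2-(di-tert-butylsilyloxy)benzoate | CCCCCCCCCCCCCCCCCCCCCOC(=O)c1ccccc1O[SiH](C(C)(C)C)C(C)(C)C
F4 | step 2 | heneicosyl 2-[bromo(di-tert-butyl)silyloxy]benzoate | CCCCCCCCCCCCCCCCCCCCCOC(=O)c1ccccc1O[Si](Br)(C(C)(C)C)C(C)(C)C
F5 | step 1 | heneicosyl methanesulfonate | CCCCCCCCCCCCCCCCCCCCCOS(C)(=O)=O
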